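The furofuran (lignan numbering, defined below) is cut through ring B (C8'–C7' and O–C7') to a ring A 2,3-dihydrofuran carrying C9 as a hydroxymethyl group, and ring A is traced to a cis-γ-butyrolactone. The key step, a carbene-catalysed homoenolate [3+2] annulation, joins C8 to C7 and the C7 oxygen to C9', closing ring A and setting C7 and C8 in one operation. It exploits the cis (endo) relationship in ring A between the guaiacyl group on C7 and C9 on C8. Its precursors are 4-formyl-2-methoxyphenyl methanesulfonate and (E)-4-(tert-butyldiphenylsilyloxy)but-2-enal. Ring B then follows from a Prins-type closure with a silyl-protected vanillin.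

Key step: step 4

Numbering used: C7/C8/C9 on the guaiacyl side, C7'/C8'/C9' on the prenyloxyaryl side; ring A = C7–O–C9'–C8'–C8, ring B = C7'–O–C9–C8–C8'. The target is (7S,8S,7'R,8'S), with the guaiacyl group endo on ring A and the prenyloxyaryl group exo on ring B.

Assumption: the (5aS,10bR) enantiomer of the aminoindanol-derived N-mesityl triazolium salt is taken to deliver the (4S,5S)-lactone; if the sense of induction proves opposite, its (5aR,10bS) enantiomer is used instead.

Step 1
Reactants: 1 vanillin; 2 methanesulfonyl chloride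
Product: 3 4-formyl-2-methoxyphenyl methanesulfonate
Conditions: MsCl, Et3N, CH2Cl2, 0 °C
Reagents that add atoms: methanesulfonyl chloride 2, CS(=O)(=O)Cl
Why: O-Sulfonylation of a phenol with MsCl and an amine base is routine, and the sulfonate both masks the phenol and makes the aldehyde a better electrophile.

Step 2
Reactants: 4 (Z)-but-2-ene-1,4-diol; 5 tert-butyldiphenylsilyl chloride
Product: 6 (Z)-4-(tert-butyldiphenylsilyloxy)but-2-en-1-ol
Conditions: TBDPSCl (1 equiv), imidazole, diol 4 (4 equiv), THF/DMF, 0 °C → rt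
Reagents that add atoms: tert-butyldiphenylsilyl chloride 5, CC(C)(C)[Si](Cl)(c1ccccc1)c1ccccc1
Why: Silylation of a symmetrical diol used in excess gives the monosilyl ether statistically (mono-protection of a diol), and the surplus diol is removed with water.

Step 3
Reactants: 6 (Z)-4-(tert-butyldiphenylsilyloxy)but-2-en-1-ol
Product: 8 (E)-4-(tert-butyldiphenylsilyloxy)but-2-enal, via (Z)-enal 7 (not isolated)
Conditions: pyridinium chlorochromate [C5H5NH][CrO3Cl], CH2Cl2, rt
Reagents that add atoms: none
Why: Chlorochromate oxidation of the allylic alcohol gives the (Z)-enal, which equilibrates to the conjugated (E)-enal under the mildly acidic conditions, a known behaviour of cis-4-silyloxybut-2-en-1-ols (allylic oxidation with Z-to-E isomerisation).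

Step 4
Reactants: 3 4-formyl-2-methoxyphenyl methanesulfonate; 8 (E)-4-(tert-butyldiphenylsilyloxy)but-2-enal
Product: 9 4-[(2S,3S)-3-(tert-butyldiphenylsilyloxymethyl)-5-oxotetrahydrofuran-2-yl]-2-methoxyphenyl methanesulfonate (cis-lactone; ring A with C9' as the carbonyl carbon)
Conditions: (5aS,10bR)-2-mesityl-5a,10b-dihydro-4H,6H-indeno[2,1-b][1,2,4]triazolo[4,3-d][1,4]oxazin-2-ium chloride (10 mol %), DBU (10 mol %), THF, rt; 3 in excess (2 equiv)
Reagents that add atoms: none
Why: DBU deprotonates the triazolium salt, the carbene adds to the formyl carbon of 8 and proton transfer gives the homoenolate, whose β-carbon C8 attacks the carbonyl carbon C7 of 3, after which tautomerisation to the acyl azolium and O-acylation by the C7 alkoxide form O–C9' and release the carbene. The closest known reaction type is the N-heterocyclic-carbene homoenolate [3+2] annulation of enals with aromatic aldehydes to γ-butyrolactones. Ring A closes as a 5-exo-trig addition–elimination of the alkoxide at the acyl azolium carbon. The relative configuration (aryl on C7 cis to the silyloxymethyl arm on C8) is the intrinsic preference of this annulation with aryl aldehydes, whereas the absolute configuration at both centres has to come from the aminoindanol backbone of the catalyst shielding one face of the homoenolate and is the least secure element of the route. The step needs bond formation at the β-carbon to outpace benzoin-type acyl-anion addition and loss of the γ-silyloxide from the homoenolate; the N-mesityl group steers the catalyst to homoenolate reactivity, the electron-withdrawing sulfonate makes 3 a receptive electrophile, and the bulky silyl ether is a reluctant leaving group.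

Step 5
Reactants: 9 cis-lactone
Product: 10 4-[(2S,3S)-3-(tert-butyldiphenylsilyloxymethyl)-5-hydroxytetrahydrofuran-2-yl]-2-methoxyphenyl methanesulfonate (lactol, both anomers)
Conditions: i-Bu2AlH (1.1 equiv), CH2Cl2, −78 °C; aq. potassium sodium tartrate
Reagents that add atoms: none
Why: Half-reduction of a γ-lactone with i-Bu2AlH at −78 °C stops at the lactol because the tetrahedral aluminium alkoxide survives until work-up, and neither the aryl sulfonate, the silyl ether nor C7/C8 is affected.

Step 6
Reactants: 10 lactol; 2 methanesulfonyl chloride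
Product: 12 4-[(2S,3S)-3-(tert-butyldiphenylsilyloxymethyl)-2,3-dihydrofuran-2-yl]-2-methoxyphenyl methanesulfonate, via anomeric mesylate 11 (not isolated)
Conditions: MsCl (1.5 equiv), Et3N (4 equiv), CH2Cl2, −40 °C → reflux; chromatography on Et3N-deactivated silica
Reagents that add atoms: none
Why: Sulfonylation of the anomeric hydroxyl followed by amine-mediated elimination (lactol dehydration to a cyclic enol ether, as used for furanoid glycals) can only remove a hydrogen from C8', so the C8'=C9' enol ether forms without touching C7 or C8.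

Step 7
Reactants: 12 silyl-protected dihydrofuran
Product: 13 4-[(2S,3S)-3-(hydroxymethyl)-2,3-dihydrofuran-2-yl]-2-methoxyphenyl methanesulfonate
Conditions: Bu4NF, THF, 0 °C → rt; aq. NH4Cl
Reagents that add atoms: none
Why: Fluoride-driven Si–O cleavage frees the C9 hydroxyl under non-acidic conditions that the enol ether tolerates, while the aryl methanesulfonate is inert to fluoride at this temperature.

Step 8
Reactants: 1 vanillin; 14 triisopropylsilyl chloride
Product: 15 3-methoxy-4-(triisopropylsilyloxy)benzaldehyde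
Conditions: TIPSCl, imidazole, DMF, rt
Reagents that add atoms: triisopropylsilyl chloride 14, CC(C)[Si](Cl)(C(C)C)C(C)C
Why: Imidazole-mediated silylation of a phenol is routine, and the bulky silyl ether withstands the Lewis acid of the next step while keeping the ring electron-rich.

Step 9
Reactants: 13 dihydrofuranyl methanol; 15 3-methoxy-4-(triisopropylsilyloxy)benzaldehyde
Product: 17 (7S,8S,7'R,8'S)-furofuran with the 4-mesyloxy-3-methoxyphenyl group endo at C7 plus the 3-methoxy-4-(triisopropylsilyloxy)phenyl group exo at C7', via silyl acetal 16 (not isolated)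
Conditions: TMSOTf (1.2 equiv), CH2Cl2, −78 → −20 °C (hold); then Et3SiH (2 equiv), −78 → −20 °C; aq. NaHCO3
Reagents that add atoms: none
Why: Condensation of the C9 hydroxyl with aldehyde 15 gives an aryl oxocarbenium ion that is attacked by the enol-ether carbon C8' (Prins-type oxocarbenium–enol ether cyclisation, known for 2,3-dihydrofuran-3-ylmethanols with aryl aldehyde equivalents), the tether forcing C7' onto the face of C8' that already carries C9 (cis ring fusion), after which the silane reduces the C9' acetal (ionic hydrogenation), and the C7' aryl should settle exo, trans to C9', because closure at this electron-rich benzylic centre is reversible under TMSOTf before hydride is added, whereas the mesyloxy-substituted aryl keeps C7 from ionising and so preserves its endo configuration.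

Step 10
Reactants: 17 silyl-protected furofuran; 18 prenyl bromide (1-bromo-3-methylbut-2-ene)
Product: 20 (7S,8S,7'R,8'S)-furofuran with the 4-mesyloxy-3-methoxyphenyl group at C7 plus the 3-methoxy-4-(3-methylbut-2-enyloxy)phenyl group at C7', via phenoxide 19 (not isolated)
Conditions: Bu4NF (1.05 equiv), THF, 0 °C; then prenyl bromide (1.5 equiv), 0 °C → rt
Reagents that add atoms: prenyl bromide 18, CC(C)=CCBr
Why: Fluoride cleaves the aryl silyl ether to the tetrabutylammonium phenoxide, which is O-alkylated in the same flask by the allylic bromide in an SN2 reaction (one-pot desilylation–Williamson etherification), the aryl sulfonate and the furofuran being inert.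

Step 11
Reactants: 20 prenylated furofuran mesylate
Product: 21 target, 2-methoxy-4-{(1S,3aS,4R,6aS)-4-[3-methoxy-4-(3-methylbut-2-enyloxy)phenyl]tetrahydro-1H,3H-furo[3,4-c]furan-1-yl}phenol
Conditions: KOH, MeOH/THF/H2O, 50 °C; aq. NH4Cl
Reagents that add atoms: none
Why: Aryl methanesulfonates are cleaved by hydroxide (sulfonate ester hydrolysis), which releases the phenol without affecting the prenyl ether, the cyclic benzylic ethers or any stereocentre.

Compound list
1 | vanillin | COc1cc(C=O)ccc1O | starting material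
2 | methanesulfonyl chloride | CS(=O)(=O)Cl | starting material
3 | 4-formyl-2-methoxyphenyl methanesulfonate | CS(=O)(=O)Oc1ccc(C=O)cc1OC | intermediate
4 | (Z)-but-2-ene-1,4-diol | OC/C=C\CO | starting material
5 | tert-butyldiphenylsilyl chloride | CC(C)(C)[Si](Cl)(c1ccccc1)c1ccccc1 | starting material
6 | (Z)-4-(tert-butyldiphenylsilyloxy)but-2-en-1-ol | OC/C=C\CO[Si](c1ccccc1)(c1ccccc1)C(C)(C)C | intermediate
7 | (Z)-4-(tert-butyldiphenylsilyloxy)but-2-enal | O=C/C=C\CO[Si](c1ccccc1)(c1ccccc1)C(C)(C)C | intermediate
8 | (E)-4-(tert-butyldiphenylsilyloxy)but-2-enal | O=C/C=C/CO[Si](c1ccccc1)(c1ccccc1)C(C)(C)C | intermediate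
9 | 4-[(2S,3S)-3-(tert-butyldiphenylsilyloxymethyl)-5-oxotetrahydrofuran-2-yl]-2-methoxyphenyl methanesulfonate (cis-lactone) | CS(=O)(=O)Oc1ccc(cc1OC)[C@H]2OC(=O)C[C@H]2CO[Si](c1ccccc1)(c1ccccc1)C(C)(C)C | intermediate
10 | 4-[(2S,3S)-3-(tert-butyldiphenylsilyloxymethyl)-5-hydroxytetrahydrofuran-2-yl]-2-methoxyphenyl methanesulfonate (lactol, anomers) | CS(=O)(=O)Oc1ccc(cc1OC)[C@H]2OC(O)C[C@H]2CO[Si](c1ccccc1)(c1ccccc1)C(C)(C)C | intermediate
11 | anomeric methanesulfonate of lactol 10 | CS(=O)(=O)Oc1ccc(cc1OC)[C@H]2OC(OS(C)(=O)=O)C[C@H]2CO[Si](c1ccccc1)(c1ccccc1)C(C)(C)C | intermediate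
12 | 4-[(2S,3S)-3-(tert-butyldiphenylsilyloxymethyl)-2,3-dihydrofuran-2-yl]-2-methoxyphenyl methanesulfonate | CS(=O)(=O)Oc1ccc(cc1OC)[C@H]2OC=C[C@H]2CO[Si](c1ccccc1)(c1ccccc1)C(C)(C)C | intermediate
13 | 4-[(2S,3S)-3-(hydroxymethyl)-2,3-dihydrofuran-2-yl]-2-methoxyphenyl methanesulfonate | CS(=O)(=O)Oc1ccc(cc1OC)[C@H]2OC=C[C@H]2CO | intermediate
14 | triisopropylsilyl chloride | CC(C)[Si](Cl)(C(C)C)C(C)C | starting material
15 | 3-methoxy-4-(triisopropylsilyloxy)benzaldehyde | COc1cc(C=O)ccc1O[Si](C(C)C)(C(C)C)C(C)C | intermediate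
16 | C9' O-trimethylsilyl acetal of furofuran 17 (anomers at C9') | COc1cc([C@H]2OC(O[Si](C)(C)C)[C@@H]3[C@H]2CO[C@H]3c2ccc(O[Si](C(C)C)(C(C)C)C(C)C)c(OC)c2)ccc1OS(C)(=O)=O | intermediate
17 | (7S,8S,7'R,8'S)-furofuran, 4-O-mesyl on the C7 aryl (endo), 4'-O-triisopropylsilyl on the C7' aryl (exo) | COc1cc([C@H]2OC[C@@H]3[C@H]2CO[C@H]3c2ccc(O[Si](C(C)C)(C(C)C)C(C)C)c(OC)c2)ccc1OS(C)(=O)=O | intermediate
18 | prenyl bromide (1-bromo-3-methylbut-2-ene) | CC(C)=CCBr | starting material
19 | tetrabutylammonium 4'-phenoxide of the (7S,8S,7'R,8'S)-furofuran mesylate | CCCC[N+](CCCC)(CCCC)CCCC.COc1cc([C@H]2OC[C@@H]3[C@H]2CO[C@H]3c2ccc([O-])c(OC)c2)ccc1OS(C)(=O)=O | intermediate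
20 | (7S,8S,7'R,8'S)-furofuran, 4-O-mesyl on the C7 aryl, 4'-O-prenyl on the C7' aryl | COc1cc([C@H]2OC[C@@H]3[C@H]2CO[C@H]3c2ccc(OCC=C(C)C)c(OC)c2)ccc1OS(C)(=O)=O | intermediate
21 | 2-methoxy-4-{(1S,3aS,4R,6aS)-4-[3-methoxy-4-(3-methylbut-2-enyloxy)phenyl]tetrahydro-1H,3H-furo[3,4-c]furan-1-yl}phenol | COc1cc([C@H]2OC[C@@H]3[C@H]2CO[C@H]3c2ccc(OCC=C(C)C)c(OC)c2)ccc1O | target

Total step count: 11. Longest linear sequence: 9 steps (steps 2, 3, 4, 5, 6, 7, 9, 10, 11, from (Z)-but-2-ene-1,4-diol).

Steps most likely to fail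

1. Step 4. The catalyst may discriminate poorly between the faces of the homoenolate, the homoenolate may lose its γ-silyloxide by elimination, or 3 may be consumed by acyl-anion addition. The fallback is an auxiliary-controlled anti-aldol reaction followed by ozonolysis; it sets out from 3 and returns at lactol 10. (S)-4-Benzyloxazolidin-2-one is N-acylated with pent-4-enoyl chloride (n-BuLi, THF, −78 °C) to give the N-pentenoyl imide F1. In F1 the α-carbon becomes C8, the acyl carbon C9 and the allyl group C8' and C9' plus one carbon that is later cleaved off. The MgCl2-catalysed anti-aldol reaction of F1 with 3 (MgCl2 10 mol %, Et3N, Me3SiCl, EtOAc, rt) should give the silylated (2R,3S)-anti-aldol adduct F2, and aqueous HCl in THF frees the anti-aldol F3. LiBH4 (THF/MeOH, 0 °C) removes the auxiliary to give the (1S,2S)-diol F4. TBDPSCl/imidazole (CH2Cl2, 0 °C) silylates the primary hydroxyl to give the silyl ether F5. Ozonolysis (O3, CH2Cl2/MeOH, −78 °C; Me2S) then unmasks the C9' aldehyde, which closes on the C7 hydroxyl to lactol 10.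

2. Step 9. The closure may trap the C7' aryl kinetically on the concave (endo) face before it equilibrates, or prolonged exposure to the Lewis acid may start to erode C7. The fallback separates ring closure from C7' control; it sets out from 13 and 15 and returns at 20. With Et3SiH present from the start at −78 °C (TMSOTf, CH2Cl2), closure and reduction should give the 7'-endo furofuran F6 without equilibration. Bu4NF (THF, 0 °C) gives the 7'-endo phenol F7. Camphorsulfonic acid in MeCN (rt) then equilibrates C7' alone through the para-hydroxybenzylic cation, the acid epimerisation typical of phenolic furofuran lignans, toward the less congested 7'-exo phenol F8. F8 is separated and prenylated (K2CO3, prenyl bromide, DMF, rt) to 20.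

3. Step 6. The anomeric sulfonate may collapse to a chloride that resists elimination, or the enol ether may hydrate or oligomerise in the presence of the amine hydrochloride. The fallback is an acetal-elimination route; it sets out from 10 and returns at 12. Methanol with pyridinium p-toluenesulfonate (rt) converts the lactol into the methyl acetal F9. TMSOTf/i-Pr2NEt (CH2Cl2, −20 °C → rt) ionises the acetal and removes a proton from C8' to give 12.

Further compounds
F1 | step 4 | (S)-4-benzyl-3-(pent-4-enoyl)oxazolidin-2-one | C=CCCC(=O)N1[C@@H](Cc2ccccc2)COC1=O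
F2 | step 4 | (S)-4-benzyl-3-[(2R,3S)-2-allyl-3-(4-mesyloxy-3-methoxyphenyl)-3-(trimethylsilyloxy)propanoyl]oxazolidin-2-one | CS(=O)(=O)Oc1ccc(cc1OC)[C@@H](O[Si](C)(C)C)[C@@H](CC=C)C(=O)N1[C@@H](Cc2ccccc2)COC1=O
F3 | step 4 | (S)-4-benzyl-3-[(2R,3S)-2-allyl-3-hydroxy-3-(4-mesyloxy-3-methoxyphenyl)propanoyl]oxazolidin-2-one | CS(=O)(=O)Oc1ccc(cc1OC)[C@@H](O)[C@@H](CC=C)C(=O)N1[C@@H](Cc2ccccc2)COC1=O
F4 | step 4 | 4-[(1S,2S)-1-hydroxy-2-(hydroxymethyl)pent-4-enyl]-2-methoxyphenyl methanesulfonate | CS(=O)(=O)Oc1ccc(cc1OC)[C@@H](O)[C@@H](CC=C)CO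
F5 | step 4 | 4-[(1S,2S)-2-(tert-butyldiphenylsilyloxymethyl)-1-hydroxypent-4-enyl]-2-methoxyphenyl methanesulfonate | CS(=O)(=O)Oc1ccc(cc1OC)[C@@H](O)[C@@H](CC=C)CO[Si](c1ccccc1)(c1ccccc1)C(C)(C)C
F6 | step 9 | (7S,8S,7'S,8'S)-furofuran (C7' epimer of 17, both aryl groups endo), 4-O-mesyl and 4'-O-triisopropylsilyl | COc1cc([C@H]2OC[C@@H]3[C@H]2CO[C@@H]3c2ccc(O[Si](C(C)C)(C(C)C)C(C)C)c(OC)c2)ccc1OS(C)(=O)=O
F7 | step 9 | (7S,8S,7'S,8'S)-furofuran 4'-phenol, 4-O-mesyl (7'-endo) | COc1cc([C@H]2OC[C@@H]3[C@H]2CO[C@@H]3c2ccc(O)c(OC)c2)ccc1OS(C)(=O)=O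
F8 | step 9 | (7S,8S,7'R,8'S)-furofuran 4'-phenol, 4-O-mesyl (7'-exo) | COc1cc([C@H]2OC[C@@H]3[C@H]2CO[C@H]3c2ccc(O)c(OC)c2)ccc1OS(C)(=O)=O
F9 | step 6 | 4-[(2S,3S)-3-(tert-butyldiphenylsilyloxymethyl)-5-methoxytetrahydrofuran-2-yl]-2-methoxyphenyl methanesulfonate (anomers) | CS(=O)(=O)Oc1ccc(cc1OC)[C@H]2OC(OC)C[C@H]2CO[Si](c1ccccc1)(c1ccccc1)C(C)(C)C
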